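The data are simulated for substances that don't exist; scatter was added.

Start from the leftover in the south-west run: from 1.00 h on, the starting complex stays near 84.0 % of its charge, still 0.0630 M against 0.030 M of incoming ligand charged, so keep the books on the ligand, not on the complex.

| flask | starting complex | incoming ligand | remark | time |
|---|---|---|---|---|
| south-west | 0.075 M | 0.030 M | run made earlier |  |
| north | 0.075 M | 0.068 M | run made earlier |  |
| south | 0.11 M | 0.045 M | run made earlier |  |
| flask | 0.075 M | 0.0450 M |  | 2.5 h |

| run | time / h | starting complex / % | complex with two exchanged / % |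
|---|---|---|---|
| south-west | 0.417 | 85.7 | 2.9 |
| south-west | 1.00 | 84.5 | 6.0 |
| south-west | 2.00 | 84.5 | 5.1 |
| south-west | 3.00 | 83.0 | 5.5 |
| north | 0.833 | 71.4 | 12.4 |
| north | 1.50 | 71.4 | 8.5 |
| north | 2.50 | 74.0 | 7.5 |
| north | 3.00 | 73.8 | 10.7 |
| south | 0.250 | 86.7 | 3.5 |
| south | 0.500 | 83.9 | 6.8 |
| south | 1.33 | 82.4 | 5.0 |
| south | 3.00 | 81.3 | 4.0 |

(standard deviation of a reading: 1 percentage point)

- the earlier runs do not show how much of incoming ligand is bound; that part of a forecast is a guess

1. part of the starting complex that has reacted at 2.5 h
2. share of the unused incoming ligand that is free and not bound as idle adduct, at 2.5 h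

Call the moles of starting complex lost on the flat stretch, per mole of incoming ligand charged, the capture share, and read it as 40.0 % in the south-west run and, from 1.50 h on, as 29.7 % in the north run. Holding the starting complex at 0.075 M, draw a straight line between them in the ligand charge, and the flask stands at 35.9 %, its capture share.

Now open the ledger of the flask, whose incoming ligand is the limiting reagent at 0.0450 M against 0.075 M. Enter 0.0162 M for complex lost, one ligand each, which is my 21.6 % reacted at 2.5 h, a time inside the flat stretch of both runs. Enter 0.00515 M for the extra ligand in the complex with two exchanged, read along the same line. Close the books with 0.0236 M unassigned, and leave the free share a guess, since no reading separates free, bound and lost ligand.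

The forecast gives 21 % reacted and 70 % free, and says of its split: “This assumption is untested, so the range is wide”.

The flask gives 20.2 % reacted and 73.7 % free.

    starting complex + incoming ligand ⇌ leaving ligand + complex with one exchanged (K = 0.560, k = 0.00661 M⁻¹ s⁻¹)
    complex with one exchanged + incoming ligand ⇌ leaving ligand + complex with two exchanged (K = 3.13, k = 0.0401 M⁻¹ s⁻¹)
    complex with two exchanged + incoming ligand ⇌ leaving ligand + complex with three exchanged (K = 2.00, k = 0.0121 M⁻¹ s⁻¹)
    leaving ligand + incoming ligand ⇌ idle adduct, settled at all times (K = 17.0 M⁻¹)
    incoming ligand → decomposed reagent (k = 2.43 × 10⁻⁴ s⁻¹)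
    2 starting complex → self-condensation product (k = 1.91 × 10⁻⁵ M⁻¹ s⁻¹)

That is a capture share of 33.6 %, less than my 35.9 %. At 2.5 h the flask's incoming ligand stands as decomposed reagent 0.0178 M, idle adduct 0.00129 M, free ligand 8.05 % of its charge and 0.0223 M carried by the complexes with one, two and three exchanged, which together make 0.0450 M of the 0.0450 M charged. Extended slightly past the south-west run, the line through 40.0 % and 35.9 % puts the neighbour charged with 0.027 M of incoming ligand at a capture share of 40.8 %, hence 14.7 % reacted, and that neighbour flask gives 15.1 %.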